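**Retrosynthetic overview**

1. The strategy rests on the bond between the arene carbon and the quaternary oxirane carbon. The phenol oxygen (on the neighbouring ring carbon) and the CH2O carbon (on the oxirane carbon) flank it, so they are joined as O–C(=O) in a five-membered benzofuran-2(3H)-one ring whose C3 is the stereocentre.
2. Target 17 ⇐ acetal 16 ⇐ spiro-epoxy lactone 13: hydride cuts the lactone (its carbonyl carbon becomes the ester CH2, its ring oxygen the phenol), both oxygens are isovaleroylated, and the aldehyde is unmasked last.
3. 13 ⇐ racemic 3-chloro lactone 10 + formaldehyde 11: a catalytic asymmetric Darzens condensation forms C3–CH2, C3–O and the oxirane.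
4. 10 ⇐ lactone 8 (chlorination) ⇐ aryl acetate 6 ⇐ aryl bromide 3 + Reformatsky reagent 5 ⇐ 4-bromo-3-hydroxybenzaldehyde 1.
5. Ring order: arene bought; lactone closed (step 4); oxirane closed on it as a spiro ring (step 6); lactone opened again (step 7).

Key step: step 6

Assumption: the face preference of the ammonium catalyst on this new substrate cannot be predicted with confidence; of the two pseudoenantiomeric salts, the one that furnishes (R)-13 is taken.

**Step 1**
Reactants: 1 4-bromo-3-hydroxybenzaldehyde
Product: 2 2-bromo-5-(dimethoxymethyl)phenol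
Conditions: HC(OMe)3, MeOH, TsOH·H2O (cat.), rt; Et3N quench
Reagents that add atoms: trimethyl orthoformate COC(OC)OC; methanol CO
Why: Acid-catalysed acetalization with the orthoformate as water scavenger masks the aldehyde, the only electrophile that would later compete with formaldehyde, as a dimethyl acetal that is stable to the basic, organometallic and hydride steps ahead.

**Step 2**
Reactants: 2 2-bromo-5-(dimethoxymethyl)phenol
Product: 3 2-(benzyloxy)-1-bromo-4-(dimethoxymethyl)benzene
Conditions: BnBr, K2CO3, DMF, rt
Reagents that add atoms: benzyl bromide BrCc1ccccc1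
Why: Williamson ether synthesis of the phenoxide under basic conditions leaves the acetal untouched and installs a group that is removed later by neutral hydrogenolysis.

**Step 3**
Reactants: 3 2-(benzyloxy)-1-bromo-4-(dimethoxymethyl)benzene; 4 benzyl bromoacetate
Product: 6 benzyl 2-[2-(benzyloxy)-4-(dimethoxymethyl)phenyl]acetate, via Reformatsky reagent 5 (not isolated)
Conditions: 4, Zn dust (Me3SiCl-activated), THF, 25–40 °C; then 3, Pd(dba)2 (2 mol%), P(t-Bu)3 (2 mol%), THF, rt; NaHCO3 work-up
Reagents that add atoms: none
Why: Zinc inserts into the C–Br bond of 4 and the resulting zinc ester enolate is arylated by 3 under zerovalent palladium catalysis (Negishi-type coupling of a Reformatsky reagent by oxidative addition, transmetalation and reductive elimination), which is neutral enough for the acetal and both benzyl groups.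

**Step 4**
Reactants: 6 benzyl 2-[2-(benzyloxy)-4-(dimethoxymethyl)phenyl]acetate
Product: 8 6-(dimethoxymethyl)benzofuran-2(3H)-one, via hydroxy acid 7 (not isolated)
Conditions: H2 (1 atm), 10% Pd/C, dry EtOAc, rt, stopped after uptake of 2 equiv; filter; then DCC, 0 °C→rt
Reagents that add atoms: none
Why: Hydrogenolysis of the benzyl ether and benzyl ester frees phenol and acid without acid or base, and carbodiimide-mediated lactonization then closes the five-membered aryl lactone with the acetal in place, so that a free aldehyde never meets the acidic lactone CH2 (which would invite Knoevenagel self-condensation).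

**Step 5**
Reactants: 8 6-(dimethoxymethyl)benzofuran-2(3H)-one
Product: 10 3-chloro-6-(dimethoxymethyl)benzofuran-2(3H)-one (racemic), via silyl ketene acetal 9 (not isolated)
Conditions: LiN(SiMe3)2 (1.05 equiv), Me3SiCl (1.2 equiv), THF, −78 °C; then N-chlorosuccinimide (1.05 equiv), −78→0 °C; pH 7 buffer
Reagents that add atoms: N-chlorosuccinimide O=C1CCC(=O)N1Cl
Why: O-Silylation of the lactone enolate gives the aromatic 2-silyloxybenzofuran, and electrophilic α-chlorination of this silyl ketene acetal at C3 should stop at the monochloride because no base strong enough to re-enolize the more acidic product remains.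

**Step 6**
Reactants: 10 3-chloro-6-(dimethoxymethyl)benzofuran-2(3H)-one (racemic); 11 formaldehyde (monomer, from cracked paraformaldehyde)
Product: 13 (R)-6-(dimethoxymethyl)-2H-spiro[benzofuran-3,2'-oxiran]-2-one, via chlorohydrin alkoxide 12 (not isolated)
Conditions: O-allyl-N-(9-anthracenylmethyl)cinchonidinium or -cinchoninium bromide (10 mol%, the pseudoenantiomer selected for (R)-13), K2CO3 (dry powder, 1.5 equiv), CH2O (2 equiv, added slowly as a cold toluene solution), toluene/CH2Cl2 (4:1), −40 °C
Reagents that add atoms: none
Why: Proposed new method: solid K2CO3 removes the acidic C3–H of 10 and the chiral quaternary ammonium cation carries the flat, aromatic 3-chlorobenzofuran-2-olate into the organic phase as a tight ion pair, whose C3 adds to formaldehyde (C3–CH2 bond) to give alkoxide 12, which then displaces chloride from the activated benzylic α-carbonyl carbon (C3–O bond); the closest known reaction types are phase-transfer and bifunctional-amine Darzens condensations of α-chloro carbonyl compounds (3-chlorooxindoles among them) with aldehydes and catalytic asymmetric hydroxymethylation of 3-substituted oxindoles with formaldehyde. The oxirane closes 3-exo-tet by backside attack, so C3 is inverted and the closure is stereospecific once the aldol step has fixed the configuration. The only stereocentre is thus controlled by the catalyst: the cation sits at the enolate oxygen between the lactone-oxygen flank and the benzo flank, its anthracenylmethyl wall leaves one face of C3 open, and attack of formaldehyde on the Si face of C3 (Cl > C2 > C3a) should give (S)-12 and from it (R)-13. Formaldehyde brings no second stereocentre, so no diastereomers arise, and its aldol addition is practically irreversible, so the facial choice is kinetic and is not eroded by retro-aldol equilibration. The selectivity needed is enantiofacial only; it is secured by the rigid bicyclic enolate with two unlike flanks, by the non-polar medium that keeps the ion pair tight, and by the insolubility of the potassium enolate, which holds back the uncatalysed path. Slow addition of formaldehyde keeps the aldolate from taking up a second formaldehyde before it closes.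

**Step 7**
Reactants: 13 (R)-6-(dimethoxymethyl)-2H-spiro[benzofuran-3,2'-oxiran]-2-one; 14 isovaleric anhydride
Product: 16 (R)-{2-[4-(dimethoxymethyl)-2-(3-methylbutanoyloxy)phenyl]oxiran-2-yl}methyl 3-methylbutanoate, via glycidol phenol 15 (not isolated)
Conditions: LiBH4 (1.0 equiv), THF, −20→0 °C; then 14 (4 equiv), Et3N, DMAP (cat.), 0 °C→rt
Reagents that add atoms: none
Why: Hydride reduction of the activated aryl glycidic lactone by LiBH4 should give the primary alcohol and release the phenol oxygen as a boron-bound aryloxide while epoxide and acetal stay inert at this temperature, and DMAP-catalysed acylation of both oxygens in the same flask caps the phenoxide before it can open the neighbouring benzylic epoxide; no bond to the stereocentre is touched, and the degenerate Payne rearrangement of this 2,2-disubstituted glycidol alkoxide returns the same enantiomer.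

**Step 8**
Reactants: 16 (R)-{2-[4-(dimethoxymethyl)-2-(3-methylbutanoyloxy)phenyl]oxiran-2-yl}methyl 3-methylbutanoate
Product: 17 (R)-{2-[4-formyl-2-(3-methylbutanoyloxy)phenyl]oxiran-2-yl}methyl 3-methylbutanoate (target)
Conditions: pyridinium p-toluenesulfonate (10 mol%), acetone/H2O (10:1), 0 °C→rt
Reagents that add atoms: water O
Why: Acid-catalysed acetal hydrolysis of an aromatic dimethyl acetal should proceed under this weak acid far faster than protonation and opening of the tertiary benzylic epoxide, which is deactivated by the ortho acyloxy group and the para carbonyl carbon, and both esters are stable at this pH.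

**Compound list**

1 | 4-bromo-3-hydroxybenzaldehyde | O=Cc1ccc(Br)c(O)c1 | starting material
2 | 2-bromo-5-(dimethoxymethyl)phenol | COC(OC)c1ccc(Br)c(O)c1 | intermediate
3 | 2-(benzyloxy)-1-bromo-4-(dimethoxymethyl)benzene | COC(OC)c1ccc(Br)c(OCc2ccccc2)c1 | intermediate
4 | benzyl bromoacetate | BrCC(=O)OCc1ccccc1 | starting material
5 | [2-(benzyloxy)-2-oxoethyl]zinc bromide (Reformatsky reagent, not isolated) | Br[Zn]CC(=O)OCc1ccccc1 | intermediate
6 | benzyl 2-[2-(benzyloxy)-4-(dimethoxymethyl)phenyl]acetate | COC(OC)c1ccc(CC(=O)OCc2ccccc2)c(OCc2ccccc2)c1 | intermediate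
7 | 2-[4-(dimethoxymethyl)-2-hydroxyphenyl]acetic acid (not isolated) | COC(OC)c1ccc(CC(=O)O)c(O)c1 | intermediate
8 | 6-(dimethoxymethyl)benzofuran-2(3H)-one | O=C1Cc2ccc(C(OC)OC)cc2O1 | intermediate
9 | {[6-(dimethoxymethyl)benzofuran-2-yl]oxy}trimethylsilane (not isolated) | COC(OC)c1ccc2cc(O[Si](C)(C)C)oc2c1 | intermediate
10 | 3-chloro-6-(dimethoxymethyl)benzofuran-2(3H)-one (racemic, configurationally labile) | O=C1Oc2cc(C(OC)OC)ccc2C1Cl | intermediate
11 | formaldehyde (from paraformaldehyde) | C=O | starting material
12 | (S)-3-chloro-6-(dimethoxymethyl)-3-(hydroxymethyl)benzofuran-2(3H)-one, formed as its alkoxide (not isolated) | O=C1Oc2cc(C(OC)OC)ccc2[C@]1(Cl)CO | intermediate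
13 | (R)-6-(dimethoxymethyl)-2H-spiro[benzofuran-3,2'-oxiran]-2-one | O=C1Oc2cc(C(OC)OC)ccc2[C@@]13CO3 | intermediate
14 | isovaleric anhydride (3-methylbutanoic anhydride) | CC(C)CC(=O)OC(=O)CC(C)C | starting material
15 | (S)-5-(dimethoxymethyl)-2-[2-(hydroxymethyl)oxiran-2-yl]phenol, formed as its lithium/boron alkoxide (not isolated) | OC[C@@]1(c2ccc(C(OC)OC)cc2O)CO1 | intermediate
16 | (R)-{2-[4-(dimethoxymethyl)-2-(3-methylbutanoyloxy)phenyl]oxiran-2-yl}methyl 3-methylbutanoate | CC(C)CC(=O)OC[C@@]1(c2ccc(C(OC)OC)cc2OC(=O)CC(C)C)CO1 | intermediate
17 | (R)-{2-[4-formyl-2-(3-methylbutanoyloxy)phenyl]oxiran-2-yl}methyl 3-methylbutanoate | CC(C)CC(=O)OC[C@@]1(c2ccc(C=O)cc2OC(=O)CC(C)C)CO1 | target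

**Step count**

Total: 8 steps. Longest linear sequence: 8 steps (from 1).

**Steps most likely to fail**

Step 6 (Proposed new method). The aldol step may discriminate poorly between the two faces for so small an electrophile. The aldolate may take up a second formaldehyde and close a five-membered ring instead of the oxirane. The enolate may be alkylated by its own chloride, or the aryl lactone may be cleaved by carbonate. The fallback uses the Sharpless asymmetric epoxidation of a 2-arylallyl alcohol, sets out from 2 and comes back at 16, so that 13 and step 7 are left out. Silylation of 2 (t-BuMe2SiCl, imidazole, DMF) should give (2-bromo-5-(dimethoxymethyl)phenoxy)(tert-butyl)dimethylsilane F1. Stille coupling with 2-(tributylstannyl)prop-2-en-1-ol (Pd(PPh3)4, CuI, DMF, 60 °C, no fluoride) should give 2-[2-(tert-butyldimethylsilyloxy)-4-(dimethoxymethyl)phenyl]prop-2-en-1-ol F2. Epoxidation with Ti(Oi-Pr)4 (cat.), L-(+)-diisopropyl tartrate, t-BuOOH and 4 Å sieves in CH2Cl2 at −20 °C should give (S)-{2-[2-(tert-butyldimethylsilyloxy)-4-(dimethoxymethyl)phenyl]oxiran-2-yl}methanol F3, the oxygen being delivered to the same face as in the conversion of allyl alcohol into (S)-glycidol. Acylation with 14 and DMAP should give (R)-{2-[2-(tert-butyldimethylsilyloxy)-4-(dimethoxymethyl)phenyl]oxiran-2-yl}methyl 3-methylbutanoate F4. Bu4NF in THF at 0 °C in the presence of more 14 then exchanges the aryl silyl ether for the isovalerate as the phenoxide is set free, which gives 16.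

Step 7. The phenoxide may open the neighbouring benzylic epoxide (quinone-methide-type ionization followed by hydride capture), hydride may attack the epoxide, or the boron-bound alkoxide may acylate incompletely. The fallback never lets hydride and a free phenoxide meet; it sets out from 13 and comes back at 16. Methanolysis of the aryl lactone (MeOH, cat. Et3N, 0 °C) should give methyl (R)-2-[4-(dimethoxymethyl)-2-hydroxyphenyl]oxirane-2-carboxylate F5 with a neutral phenol. Silylation (t-BuMe2SiCl, imidazole) should give methyl (R)-2-[2-(tert-butyldimethylsilyloxy)-4-(dimethoxymethyl)phenyl]oxirane-2-carboxylate F6. Reduction of the glycidic ester with i-Bu2AlH in CH2Cl2 at −78 °C should give the epoxy alcohol F3 described above, which is carried through F4 to 16 as in the first fallback.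

Step 5. Chlorination may run on to the 3,3-dichloride through proton shuffling, the silyl ketene acetal may form incompletely, or the labile α-chloro aryl lactone may be lost on work-up. The fallback replaces halogenation of the enolate by hydroxylation and deoxychlorination; it sets out from 8 and comes back at 10. The potassium enolate of 8 (KN(SiMe3)2, THF, −78 °C) is oxidized with 2-(phenylsulfonyl)-3-phenyloxaziridine, which should give 3-hydroxy-6-(dimethoxymethyl)benzofuran-2(3H)-one F7 and cannot over-react. SOCl2 and pyridine in CH2Cl2 at 0 °C, the usual way from 3-hydroxyoxindoles to 3-chlorooxindoles, then should give 10, with pyridine keeping the medium safe for the acetal.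

**Further compounds**

F1 | step 6 | (2-bromo-5-(dimethoxymethyl)phenoxy)(tert-butyl)dimethylsilane | COC(OC)c1ccc(Br)c(O[Si](C)(C)C(C)(C)C)c1
F2 | step 6 | 2-[2-(tert-butyldimethylsilyloxy)-4-(dimethoxymethyl)phenyl]prop-2-en-1-ol | COC(OC)c1ccc(C(=C)CO)c(O[Si](C)(C)C(C)(C)C)c1
F3 | step 6 | (S)-{2-[2-(tert-butyldimethylsilyloxy)-4-(dimethoxymethyl)phenyl]oxiran-2-yl}methanol | OC[C@@]1(c2ccc(C(OC)OC)cc2O[Si](C)(C)C(C)(C)C)CO1
F4 | step 6 | (R)-{2-[2-(tert-butyldimethylsilyloxy)-4-(dimethoxymethyl)phenyl]oxiran-2-yl}methyl 3-methylbutanoate | CC(C)CC(=O)OC[C@@]1(c2ccc(C(OC)OC)cc2O[Si](C)(C)C(C)(C)C)CO1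
F5 | step 7 | methyl (R)-2-[4-(dimethoxymethyl)-2-hydroxyphenyl]oxirane-2-carboxylate | COC(=O)[C@@]1(c2ccc(C(OC)OC)cc2O)CO1
F6 | step 7 | methyl (R)-2-[2-(tert-butyldimethylsilyloxy)-4-(dimethoxymethyl)phenyl]oxirane-2-carboxylate | COC(=O)[C@@]1(c2ccc(C(OC)OC)cc2O[Si](C)(C)C(C)(C)C)CO1
F7 | step 5 | 3-hydroxy-6-(dimethoxymethyl)benzofuran-2(3H)-one (racemic) | O=C1Oc2cc(C(OC)OC)ccc2C1O
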